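Ring A (cyclopentane) and ring B (dearomatised benzoylphloroglucinol) are separated at the bond between the CH2 link and ring B. Forward, this is a reductive Knoevenagel alkylation of the gem-diprenyl triketone with the ring A carbaldehyde.
Ring B comes from phloroglucinol by Friedel-Crafts benzoylation, then alkylative dearomatisation that places two prenyl groups on one carbon.
Ring A is cut between the CH bearing the isopropenyl group and the CH bearing the CH2 link. This unfolds it to acyclic (2S,3S)-2,3-epoxygeraniol, the kind of oxidised geranyl chain from which ring A is presumed to arise in nature. Forward, a cobalt-catalysed radical cycloisomerisation closes it.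
Enabling feature: in ring A the CH(CH2) carbon sits next to the C(OH)CH3 carbon, so the two map onto a trisubstituted epoxide whose only accessible end is that CH. It is separated from the CH(isopropenyl) carbon by C(OH)CH3, CH2 and CH2, a 5-hexenyl radical/alkene relation, and the isopropenyl group is what remains of a tertiary radical that loses H.
Order of rings: ring B is present from the start (aromatic, dearomatised in step 5) and ring A forms in step 2. One Sharpless epoxidation sets the carbinol centre, which controls the other two.
Key step: step 2

Remarks: locants C1 to C8 follow geraniol (C1 = CH2OH carbon). dmgH is the monoanion of dimethylglyoxime and py is pyridine. Ring B is a set of rapidly interconverting enol tautomers, and all SMILES are assumed to use the tautomer of the target string.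

Step 1
Reactants: 1 geraniol
Product: 2 (2S,3S)-2,3-epoxygeraniol
Conditions: Ti(OiPr)4 (5 mol %), L-(+)-diethyl tartrate (7 mol %), t-BuOOH (1.5 equiv, decane), 4 Å MS, CH2Cl2, -20 °C
Reagents that add atoms: tert-butyl hydroperoxide, CC(C)(C)OO
Why: Sharpless asymmetric epoxidation: the complex formed from Ti(OiPr)4 and the tartrate binds the allylic alcohol, so only the C2=C3 double bond reacts, and L-(+)-diethyl tartrate directs oxygen to the face that gives the (2S,3S)-epoxide, fixing C3 as the future carbinol centre.

Step 2
Reactants: 2 (2S,3S)-2,3-epoxygeraniol
Product: 3 (1S,2S,3S)-2-(hydroxymethyl)-1-methyl-3-(prop-1-en-2-yl)cyclopentan-1-ol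
Conditions: Co(dmgH)2(py)Cl (10 mol %), NaBH4 (20 mol %), iPr2NEt (1 equiv), MeCN/MeOH 4:1 (0.02 M), Ar, blue LEDs (450 nm), 25 °C
Reagents that add atoms: none
Why: NaBH4 reduces the precatalyst to the monovalent cobalt nucleophile [Co(dmgH)2(py)]-, whose flat, bulky ligand set lets it open the trisubstituted epoxide of 2 only at the secondary carbon C2 (SN2), so the C3-O bond and the C3 configuration from step 1 are never touched, and blue light then breaks the weak Co-C bond and frees the secondary C2 radical. This 5-hexenyl-type radical closes ring A 5-exo-trig onto C6 of the C6=C7 double bond (C2-C6 bond, accelerated by the fully substituted C3), divalent cobalt takes a hydrogen atom from a methyl group of the tertiary C7 radical to leave the isopropenyl group, and iPr2NEt deprotonates the cobalt hydride back to monovalent cobalt, so the step is a redox-neutral isomerisation. The closest known reaction types are the radical cyclisation of epoxy-olefins mediated by Co(dmgH)2(py) complexes and ending in dehydrocobaltation, and the alkyl-Heck-type cyclisation of alkyl iodides catalysed by the same complexes under blue light. C6 relative to C2 is controlled in the chair-like transition state by the C7 methyl group that is cis to the chain: it keeps the CH2OH group on the radical carbon from pointing toward the alkene, which makes CH2OH and the new C7 substituent trans. C2 and C6 relative to C3 are controlled by allylic-type 1,2-strain: the outward CH2OH group on the flat radical carbon eclipses the pseudo-equatorial site of C3, which is therefore taken by OH (small, hydrogen-bonded to CH2OH) while CH3 goes pseudo-axial, giving CH2OH cis to OH and isopropenyl cis to CH3, the one diastereomer without cis-vicinal carbon substituents. The step needs regioselective opening (secured by the tertiary versus secondary epoxide carbons), ring closure faster than hydrogen abstraction from the open radical (low cobalt loading, dilution, fast 5-exo rate), and the terminal rather than the tetrasubstituted alkene (the bulky cobalt centre reaches only the methyl hydrogens, and the base removes the hydride before it can add back).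

Step 3
Reactants: 3 (1S,2S,3S)-2-(hydroxymethyl)-1-methyl-3-(prop-1-en-2-yl)cyclopentan-1-ol
Product: 4 (1R,2S,5S)-2-hydroxy-2-methyl-5-(prop-1-en-2-yl)cyclopentane-1-carbaldehyde
Conditions: TEMPO (10 mol %), PhI(OAc)2 (1.1 equiv), CH2Cl2, 0 to 23 °C
Reagents that add atoms: none
Why: Oxoammonium (TEMPO) oxidation takes only the primary alcohol, leaves the tertiary alcohol and the 1,1-disubstituted alkene alone, and runs without base, so the β-hydroxy aldehyde should neither eliminate water nor leave its most stable configuration.

Step 4
Reactants: 5 phloroglucinol, 6 benzoyl chloride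
Product: 7 2,4,6-trihydroxybenzophenone
Conditions: AlCl3 (3.5 equiv), PhNO2, 65 °C, then aq. HCl
Reagents that add atoms: none
Why: Friedel-Crafts acylation of a very electron-rich arene, in which the chelated aryl ketone that forms is deactivated, so the reaction should stop after one benzoyl group.

Step 5
Reactants: 7 2,4,6-trihydroxybenzophenone, 8 prenyl bromide (2 equiv)
Product: 9 2-benzoyl-3,5-dihydroxy-6,6-bis(3-methylbut-2-en-1-yl)cyclohexa-2,4-dien-1-one
Conditions: NaOMe (2.1 equiv), MeOH, 0 to 23 °C, slow addition of 8
Reagents that add atoms: none
Why: Alkylative dearomatisation of an acylphloroglucinol (the reaction type that gives hop beta-acids and acylfilicinic acids): in methanolic NaOMe the phenolate reacts at carbon, and the first-formed 3-prenyl compound is alkylated again at its more electron-rich prenylated carbon, which breaks aromaticity, forms no stereocentre and leaves one free ring CH for step 6.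

Step 6
Reactants: 4 (1R,2S,5S)-2-hydroxy-2-methyl-5-(prop-1-en-2-yl)cyclopentane-1-carbaldehyde, 9 2-benzoyl-3,5-dihydroxy-6,6-bis(3-methylbut-2-en-1-yl)cyclohexa-2,4-dien-1-one
Product: 11 hypercalin B, via alkylidene trione 10 (not isolated)
Conditions: Hantzsch ester (diethyl 2,6-dimethyl-1,4-dihydropyridine-3,5-dicarboxylate, 1.2 equiv), L-proline (10 mol %), CH2Cl2, 23 °C
Reagents that add atoms: none
Why: Three-component reductive alkylation (Knoevenagel condensation, then transfer hydrogenation): the only free ring carbon of the vinylogous acid 9 condenses with 4 to the electron-poor alkylidene trione 10, which takes hydride from the Hantzsch ester at the former aldehyde carbon, while no stereocentre is formed and the centre next to the aldehyde already has its most stable configuration (trans to both neighbouring carbon substituents), so reversible enamine formation should not scramble it.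

Compound list
1 | geraniol, (2E)-3,7-dimethylocta-2,6-dien-1-ol | CC(C)=CCC/C(C)=C/CO | starting material
2 | (2S,3S)-2,3-epoxygeraniol, [(2S,3S)-3-methyl-3-(4-methylpent-3-en-1-yl)oxiran-2-yl]methanol | CC(C)=CCC[C@]1(C)O[C@H]1CO | intermediate
3 | (1S,2S,3S)-2-(hydroxymethyl)-1-methyl-3-(prop-1-en-2-yl)cyclopentan-1-ol (CH2OH cis to OH, trans to isopropenyl) | C=C(C)[C@H]1CC[C@](C)(O)[C@@H]1CO | intermediate
4 | (1R,2S,5S)-2-hydroxy-2-methyl-5-(prop-1-en-2-yl)cyclopentane-1-carbaldehyde | C=C(C)[C@H]1CC[C@](C)(O)[C@@H]1C=O | intermediate
5 | phloroglucinol | Oc1cc(O)cc(O)c1 | starting material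
6 | benzoyl chloride | O=C(Cl)c1ccccc1 | starting material
7 | 2,4,6-trihydroxybenzophenone | O=C(c1ccccc1)c1c(O)cc(O)cc1O | intermediate
8 | prenyl bromide, 1-bromo-3-methylbut-2-ene | CC(C)=CCBr | starting material
9 | 2-benzoyl-3,5-dihydroxy-6,6-bis(3-methylbut-2-en-1-yl)cyclohexa-2,4-dien-1-one | O=C(c1ccccc1)C1=C(O)C=C(O)C(CC=C(C)C)(CC=C(C)C)C1=O | intermediate
10 | alkylidene trione (Knoevenagel adduct of 4 and 9, geometry of the new C=C not defined) | C=C(C)[C@H]1CC[C@](C)(O)[C@@H]1C=C1C(=O)C(CC=C(C)C)(CC=C(C)C)C(=O)C(C(=O)c2ccccc2)=C1O | intermediate
11 | hypercalin B, 2-benzoyl-3,5-dihydroxy-4-{[(1R,2S,5S)-2-hydroxy-2-methyl-5-(prop-1-en-2-yl)cyclopentyl]methyl}-6,6-bis(3-methylbut-2-en-1-yl)cyclohexa-2,4-dien-1-one | C=C(C)[C@H]1CC[C@](C)(O)[C@@H]1CC1=C(O)C(CC=C(C)C)(CC=C(C)C)C(=O)C(C(=O)c2ccccc2)=C1O | target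

Total step count: 6.
Longest linear sequence: 4 steps (1, 2, 3, 6). The ring B branch (steps 4 and 5) joins in step 6.

Steps most likely to fail

**Step 2.** Three processes could spoil it: slow attack of the cobalt nucleophile at the hindered C2, hydrogen abstraction from the open-chain radical before ring closure, and poor facial selectivity with respect to C3. The fallback isolates the radical precursor and locks it in a temporary ring.
- It sets out from 2. LiI/AcOH in THF should open the epoxide at C2 to the iodohydrin (2R,3S)-2-iodo-3,7-dimethyloct-6-ene-1,3-diol F1.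
- 2,2-Dimethoxypropane/PPTS then ties the 1,3-diol into the acetonide (4S,5R)-5-iodo-2,2,4-trimethyl-4-(4-methylpent-3-en-1-yl)-1,3-dioxane F2.
- The alkyl-Heck-type cyclisation of this secondary iodide (Co(dmgH)2(py)Cl and NaBH4 in catalytic amounts, iPr2NEt, MeCN, blue LEDs) forms the same C2-C6 bond. The radical now sits in a six-membered ring, which strongly favours the cis-fused bicycle and so places CH2O and the ring oxygen on one face. The product is (4aS,5S,7aS)-2,2,7a-trimethyl-5-(prop-1-en-2-yl)hexahydrocyclopenta[d][1,3]dioxine F3.
- Aqueous AcOH removes the acetonide, and the route is rejoined at 3.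

**Step 6.** The β-hydroxy aldehyde could lose water by enamine-triggered elimination, open by retro-aldol reaction, or condense too slowly because it is hindered. The fallback forms the same bond by substitution instead of condensation.
- It sets out from 3. An Appel reaction (I2, PPh3, imidazole, CH2Cl2) should convert only the primary alcohol into (1S,2R,3S)-2-(iodomethyl)-1-methyl-3-(prop-1-en-2-yl)cyclopentan-1-ol F4.
- The potassium salt of 9 (K2CO3, DMF, 50 °C) is alkylated at its free ring carbon with F4. The weakly basic enolate leaves the tertiary alcohol protonated.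
- The route is rejoined at 11.

**Step 5.** Alkylation could occur at the unsubstituted ring carbon, and the nucleophilic product 9 could take up a third prenyl group. The fallback changes the order of events so that the ring A unit blocks one ring carbon first.
- It sets out from 7 and 4. The same reductive alkylation (Hantzsch ester, L-proline, EtOH), run with excess 7, should give {2,4,6-trihydroxy-3-{[(1R,2S,5S)-2-hydroxy-2-methyl-5-(prop-1-en-2-yl)cyclopentyl]methyl}phenyl}(phenyl)methanone F5.
- Double prenylation with 8 (NaOMe, MeOH, 0 °C) then follows the trialkylation pattern of hop beta-acids. The second prenyl group should enter at the less hindered, already prenylated carbon.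
- The route is rejoined at 11.

Further compounds
F1 | step 2 | (2R,3S)-2-iodo-3,7-dimethyloct-6-ene-1,3-diol | CC(C)=CCC[C@](C)(O)[C@H](I)CO
F2 | step 2 | (4S,5R)-5-iodo-2,2,4-trimethyl-4-(4-methylpent-3-en-1-yl)-1,3-dioxane | CC(C)=CCC[C@]1(C)OC(C)(C)OC[C@H]1I
F3 | step 2 | (4aS,5S,7aS)-2,2,7a-trimethyl-5-(prop-1-en-2-yl)hexahydrocyclopenta[d][1,3]dioxine (acetonide of 3) | C=C(C)[C@H]1CC[C@]2(C)OC(C)(C)OC[C@H]12
F4 | step 6 | (1S,2R,3S)-2-(iodomethyl)-1-methyl-3-(prop-1-en-2-yl)cyclopentan-1-ol | C=C(C)[C@H]1CC[C@](C)(O)[C@@H]1CI
F5 | step 5 | {2,4,6-trihydroxy-3-{[(1R,2S,5S)-2-hydroxy-2-methyl-5-(prop-1-en-2-yl)cyclopentyl]methyl}phenyl}(phenyl)methanone | C=C(C)[C@H]1CC[C@](C)(O)[C@@H]1Cc1c(O)cc(O)c(C(=O)c2ccccc2)c1O
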